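**Retrosynthetic overview**
- The last bond cut is C2–C1' of the apigenin half. Chromone C2 is the masked acyl carbon and normally the electrophilic enone terminus. Here it serves as the nucleophile, a 2-zincated 5,7-bis(silyloxy)chromone, and it attacks the electrophilic C–Br carbon of an aryl bromide.
- The aryl bromide is 8-(4-bromophenoxy)-5-hydroxy-7,4'-dimethoxyflavone. Its diaryl ether C–O bond comes from the 8-hydroxyflavone and bis(4-bromophenyl)iodonium triflate.
- The 8-OH is installed by para-hydroxylation of 5-hydroxy-7,4'-dimethoxyflavone, which is apigenin methylated twice.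
- 5,7-Dihydroxychromone comes from 2,4,6-trihydroxyacetophenone and triethyl orthoformate.
- Ring order: rings A, B and C of the methylated half are bought with apigenin. The bridging ring arrives in the ether step. Ring C of the second half is closed on phloroacetophenone and joined last.

Assumption: the SMILES has no stereocentre and no configurationally stable axis, so the target is achiral and no stereocontrol is needed.

**Step 1**
Reactants: 1 apigenin (5,7-dihydroxy-2-(4-hydroxyphenyl)-4H-chromen-4-one)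
Product: 2 5-hydroxy-7-methoxy-2-(4-methoxyphenyl)-4H-chromen-4-one
Conditions: MeI (2.3 equiv), K2CO3 (2.5 equiv), DMF, rt, 16 h
Reagents that add atoms: iodomethane CI
Why: Williamson ether synthesis in which the 7- and 4'-phenoxides are alkylated while the 5-OH, hydrogen-bonded to C4=O, stays free under these mild conditions.

**Step 2**
Reactants: 2 5-hydroxy-7-methoxy-2-(4-methoxyphenyl)-4H-chromen-4-one
Product: 4 5,8-dihydroxy-7-methoxy-2-(4-methoxyphenyl)-4H-chromen-4-one, via potassium flavon-8-yl sulfate 3 (not isolated)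
Conditions: K2S2O8 (1.3 equiv), aq KOH, pyridine, 15 °C to rt, 24 h; acidify and filter off recovered 2; then HCl, Na2SO3, H2O, 90 °C, 40 min
Reagents that add atoms: potassium peroxodisulfate [K+].[K+].[O-]S(=O)(=O)OOS(=O)(=O)[O-]
Why: Elbs persulfate oxidation, in which the 5-phenoxide attacks peroxodisulfate through its free para carbon C8 and the resulting aryl sulfate is hydrolysed by acid too mild to cause Wessely–Moser isomerisation.

**Step 3**
Reactants: 4 5,8-dihydroxy-7-methoxy-2-(4-methoxyphenyl)-4H-chromen-4-one; 5 bis(4-bromophenyl)iodonium trifluoromethanesulfonate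
Product: 6 8-(4-bromophenoxy)-5-hydroxy-7-methoxy-2-(4-methoxyphenyl)-4H-chromen-4-one
Conditions: t-BuOK (1.05 equiv), THF/DMF, 0 °C, Ar; then 5 (1.2 equiv), 0 to 40 °C, 6 h
Reagents that add atoms: none
Why: Metal-free O-arylation with a diaryliodonium salt, in which one equivalent of base deprotonates only the unchelated 8-OH, the phenoxide binds trivalent iodine, and ligand coupling forms the ether despite two ortho substituents while leaving the C–Br bond intact.

**Step 4**
Reactants: 7 2,4,6-trihydroxyacetophenone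
Product: 9 5,7-dihydroxy-4H-chromen-4-one, via 4-ethoxy-5,7-dihydroxychromenylium perchlorate 8 (not isolated)
Conditions: HC(OEt)3 (6 equiv), 70 % HClO4 (1.1 equiv), 0 °C to rt, 2 h; the salt is kept wet and taken straight into H2O, 90 °C, 20 min
Reagents that add atoms: triethyl orthoformate CCOC(OCC)OCC; perchloric acid OCl(=O)(=O)=O (counter-ion of 8 only); water O (C4 carbonyl oxygen)
Why: Orthoformate cyclocondensation by the benzopyrylium salt route, in which the diethoxycarbenium ion formylates the enolised methyl ketone, either of the two equivalent ortho hydroxyls closes ring C, and hot water exchanges the 4-ethoxy group for the carbonyl.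

**Step 5 (key step, one pot)**
Reactants: 9 5,7-dihydroxy-4H-chromen-4-one (2.4 equiv); 6 8-(4-bromophenoxy)-5-hydroxy-7-methoxy-2-(4-methoxyphenyl)-4H-chromen-4-one (1.0 equiv)
Product: 13 8-[4-(5,7-dihydroxy-4-oxo-4H-chromen-2-yl)phenoxy]-5-hydroxy-7-methoxy-2-(4-methoxyphenyl)-4H-chromen-4-one (CNP0259871.0), via 5,7-bis(trimethylsilyloxy)chromone 10 (not isolated), via bis(chromon-2-yl)zinc 11 (not isolated), via bis(trimethylsilyl) ether of the target 12 (not isolated)
Conditions: (Me3Si)2NH, neat, 120 °C, 3 h, then vacuum; TMP2Zn·2MgCl2·2LiCl (0.55 equiv per 9), THF, −30 to 0 °C, 1 h; 6, Pd(OAc)2 (3 mol %), SPhos (6 mol %), THF, 50 °C, 12 h; 1 M HCl, THF/MeOH, rt, 30 min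
Reagents that add atoms: hexamethyldisilazane C[Si](C)(C)N[Si](C)(C)C (silyl groups of 10, 11, 12; none stays in 13); TMP2Zn·2MgCl2·2LiCl CC1(C)CCCC(C)(C)N1[Zn]N1C(C)(C)CCCC1(C)C.[Mg+2].[Cl-].[Cl-].[Mg+2].[Cl-].[Cl-].[Li+].[Cl-].[Li+].[Cl-] (zinc of 11 only)
Why: Transient silylation masks both phenols without work-up, the MgCl2-loaded TMP-zinc amide removes C2–H (alpha to the ring oxygen and acidified by Lewis-acid binding at C4=O, which also blocks carbonyl-directed C3 metalation) to give an alpha-metalated enol ether that is an acyl-anion equivalent at a normally electrophilic carbon, Negishi coupling through zerovalent palladium joins it to the electrophilic C–Br carbon of 6 (the excess organozinc covers the chelated 5-OH), and dilute acid removes the silyl groups with no stereocentre formed.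

**Compound list**
1 | apigenin | O=c1cc(-c2ccc(O)cc2)oc2cc(O)cc(O)c12 | starting material
2 | 5-hydroxy-7-methoxy-2-(4-methoxyphenyl)-4H-chromen-4-one | COc1ccc(-c2cc(=O)c3c(O)cc(OC)cc3o2)cc1 | intermediate
3 | potassium 5-hydroxy-7-methoxy-2-(4-methoxyphenyl)-4-oxo-4H-chromen-8-yl sulfate | COc1ccc(-c2cc(=O)c3c(O)cc(OC)c(OS(=O)(=O)[O-])c3o2)cc1.[K+] | intermediate
4 | 5,8-dihydroxy-7-methoxy-2-(4-methoxyphenyl)-4H-chromen-4-one | COc1ccc(-c2cc(=O)c3c(O)cc(OC)c(O)c3o2)cc1 | intermediate
5 | bis(4-bromophenyl)iodonium trifluoromethanesulfonate | Brc1ccc([I+]c2ccc(Br)cc2)cc1.[O-]S(=O)(=O)C(F)(F)F | starting material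
6 | 8-(4-bromophenoxy)-5-hydroxy-7-methoxy-2-(4-methoxyphenyl)-4H-chromen-4-one | COc1ccc(-c2cc(=O)c3c(O)cc(OC)c(Oc4ccc(Br)cc4)c3o2)cc1 | intermediate
7 | 2,4,6-trihydroxyacetophenone | CC(=O)c1c(O)cc(O)cc1O | starting material
8 | 4-ethoxy-5,7-dihydroxychromenylium perchlorate | CCOc1cc[o+]c2cc(O)cc(O)c12.[O-]Cl(=O)(=O)=O | intermediate
9 | 5,7-dihydroxy-4H-chromen-4-one | O=c1ccoc2cc(O)cc(O)c12 | intermediate
10 | 5,7-bis(trimethylsilyloxy)-4H-chromen-4-one | C[Si](C)(C)Oc1cc(O[Si](C)(C)C)c2c(=O)ccoc2c1 | intermediate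
11 | bis[4-oxo-5,7-bis(trimethylsilyloxy)-4H-chromen-2-yl]zinc | C[Si](C)(C)Oc1cc(O[Si](C)(C)C)c2c(=O)cc([Zn]c3cc(=O)c4c(O[Si](C)(C)C)cc(O[Si](C)(C)C)cc4o3)oc2c1 | intermediate
12 | 8-{4-[4-oxo-5,7-bis(trimethylsilyloxy)-4H-chromen-2-yl]phenoxy}-5-hydroxy-7-methoxy-2-(4-methoxyphenyl)-4H-chromen-4-one | COc1ccc(-c2cc(=O)c3c(O)cc(OC)c(Oc4ccc(-c5cc(=O)c6c(O[Si](C)(C)C)cc(O[Si](C)(C)C)cc6o5)cc4)c3o2)cc1 | intermediate
13 | 8-[4-(5,7-dihydroxy-4-oxo-4H-chromen-2-yl)phenoxy]-5-hydroxy-7-methoxy-2-(4-methoxyphenyl)-4H-chromen-4-one (achiral) | COc1ccc(-c2cc(=O)c3c(O)cc(OC)c(Oc4ccc(-c5cc(=O)c6c(O)cc(O)cc6o5)cc4)c3o2)cc1 | target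

**Total step count:** 5 (step 5 is one pot with four operations).
**Longest linear sequence:** 4 (steps 1, 2, 3, 5).

**Three steps most likely to fail**

Step 5. Three things can go wrong:
- Zincation may occur at C3 instead of C2, or stall because MgCl2/LiCl strips the labile silyl ethers.
- The free 5-OH of 6 may quench the organozinc faster than it couples.
- The product is poorly soluble.

The fallback sets out from 9 and comes back at 13. It keeps the nucleophilic C2 but uses an isolable reagent with robust protection. Compound 9 is protected with MOMCl and NaH in DMF to give 5,7-bis(methoxymethoxy)-4H-chromen-4-one F1. Deprotonation with LiTMP in THF at −78 °C, with Bu3SnCl already present, gives 5,7-bis(methoxymethoxy)-2-(tributylstannyl)-4H-chromen-4-one F2. F2 is chromatographed and its regiochemistry is confirmed by loss of the C2–H signal before any 6 is committed. A neutral Stille coupling of F2 and 6 (Pd(PPh3)4, CuI, dioxane, 90 °C) is indifferent to the free phenol and gives the bis(methoxymethyl) ether of the target F3. Treatment with 3 M HCl in MeOH/THF at 50 °C releases 13.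

Step 2. Elbs oxidations of chelated 5-hydroxyflavones rarely exceed 20–40 %. Alkali can open ring C, and the hydroquinone can over-oxidise to the 5,8-quinone. The fallback sets out from 2 and comes back at 4. It replaces phenoxide oxidation by halogenation, borylation and oxidation. Compound 2 is methylated at O5 (MeI, K2CO3, DMF, 60 °C) to 5,7-dimethoxy-2-(4-methoxyphenyl)-4H-chromen-4-one F4. With O5 capped, NIS/TFA in CH2Cl2 iodinates C8 to give 8-iodo-5,7-dimethoxy-2-(4-methoxyphenyl)-4H-chromen-4-one F5. Miyaura borylation (B2pin2, PdCl2(dppf), KOAc, dioxane, 90 °C) gives the 8-pinacolboronate F6. H2O2 in THF/water converts F6 into 8-hydroxy-5,7-dimethoxy-2-(4-methoxyphenyl)-4H-chromen-4-one F7. BCl3 in CH2Cl2 at −40 to 0 °C then cleaves only the 5-methyl ether peri to the carbonyl and gives 4.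

Step 3. The hydroquinone mono-anion may be oxidised by the iodonium salt instead of arylated. The doubly ortho-substituted oxygen is also hindered. The fallback sets out from 4 and comes back at 6. It forms the ether by nucleophilic aromatic substitution and installs bromine afterwards. Compound 4 reacts with 1-fluoro-4-nitrobenzene (K2CO3, DMF, 60 °C) to give 5-hydroxy-7-methoxy-2-(4-methoxyphenyl)-8-(4-nitrophenoxy)-4H-chromen-4-one F8. Fe/NH4Cl in EtOH/water at 70 °C reduces it to 8-(4-aminophenoxy)-5-hydroxy-7-methoxy-2-(4-methoxyphenyl)-4H-chromen-4-one F9. A Sandmeyer reaction (NaNO2 1.0 equiv, aq HBr, 0 °C, then CuBr, 60 °C) gives 6.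

**Further compounds**
F1 | step 5 | 5,7-bis(methoxymethoxy)-4H-chromen-4-one | COCOc1cc(OCOC)c2c(=O)ccoc2c1
F2 | step 5 | 5,7-bis(methoxymethoxy)-2-(tributylstannyl)-4H-chromen-4-one | CCCC[Sn](CCCC)(CCCC)c1cc(=O)c2c(OCOC)cc(OCOC)cc2o1
F3 | step 5 | 8-{4-[5,7-bis(methoxymethoxy)-4-oxo-4H-chromen-2-yl]phenoxy}-5-hydroxy-7-methoxy-2-(4-methoxyphenyl)-4H-chromen-4-one | COCOc1cc(OCOC)c2c(=O)cc(-c3ccc(Oc4c(OC)cc(O)c5c(=O)cc(-c6ccc(OC)cc6)oc45)cc3)oc2c1
F4 | step 2 | 5,7-dimethoxy-2-(4-methoxyphenyl)-4H-chromen-4-one | COc1ccc(-c2cc(=O)c3c(OC)cc(OC)cc3o2)cc1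
F5 | step 2 | 8-iodo-5,7-dimethoxy-2-(4-methoxyphenyl)-4H-chromen-4-one | COc1ccc(-c2cc(=O)c3c(OC)cc(OC)c(I)c3o2)cc1
F6 | step 2 | 5,7-dimethoxy-2-(4-methoxyphenyl)-8-(4,4,5,5-tetramethyl-1,3,2-dioxaborolan-2-yl)-4H-chromen-4-one | COc1ccc(-c2cc(=O)c3c(OC)cc(OC)c(B4OC(C)(C)C(C)(C)O4)c3o2)cc1
F7 | step 2 | 8-hydroxy-5,7-dimethoxy-2-(4-methoxyphenyl)-4H-chromen-4-one | COc1ccc(-c2cc(=O)c3c(OC)cc(OC)c(O)c3o2)cc1
F8 | step 3 | 5-hydroxy-7-methoxy-2-(4-methoxyphenyl)-8-(4-nitrophenoxy)-4H-chromen-4-one | COc1ccc(-c2cc(=O)c3c(O)cc(OC)c(Oc4ccc([N+](=O)[O-])cc4)c3o2)cc1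
F9 | step 3 | 8-(4-aminophenoxy)-5-hydroxy-7-methoxy-2-(4-methoxyphenyl)-4H-chromen-4-one | COc1ccc(-c2cc(=O)c3c(O)cc(OC)c(Oc4ccc(N)cc4)c3o2)cc1
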